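## Structural features

The target is a 2,2-dimethylchroman: a dihydropyran ring (O1, C2, C3, C4) fused through C4a–C8a to a benzene ring in which every carbon is substituted. The benzene ring carries hydroxyl at C5, methyl at C6, hydroxyl at C7 and a 3-phenylpropanoyl chain at C8, with O1 on C8a. C4 bears a secondary hydroxyl and is the only stereocenter, (R); it has no stereogenic neighbour, so its configuration must come from a catalyst. The C4–O bond is benzylic, and C4a has oxygen donors at both ortho positions (C5, C8a) and at the para position (C7). The alcohol therefore ionises easily: acid causes loss of water to the 2H-chromene, ether formation or racemisation, and hydrogenolysis can cut the C4–O bond. The free acylphloroglucinol is oxidisable, so the phenols should be unmasked last and under neutral conditions. The real difficulty is regiochemical placement of six different substituents on one benzene ring, together with enantiocontrol at an isolated, labile carbinol. The key step exploits the fact that O1 (on C8a) and C4 (on C4a) are ortho to each other, with the C5 oxygen next to C4a and, before acylation, only hydrogen on C8 next to C8a. This is the pattern of a 3-alkoxyaryne, which takes up the oxygen of 3-methylbut-2-enal at C8a and its carbonyl carbon at C4a; the enal also supplies C2 with both methyl groups and C3.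

## Logic of the disconnections

**23 ⇒ 22.** The phenols at C5 and C7 are traced back to benzyl ethers (two aryl O–CH2 bonds). Free phenols cannot pass through the fluoride, organolithium and aryne steps, whereas benzyl ethers survive all of them and leave under neutral conditions. The demand is that hydrogenolysis cleaves two aryl benzyl ethers but spares the benzylic C4–OH and the aryl ketone.

**22 ⇒ 18 + 20.** The C8–C(=O) bond is cut. C8 is the one ring position the annulation leaves as C–H; it lies between two oxygen substituents, so it can be brominated and metalated. Adding the acyl group last keeps it out of the aryne and reduction steps and removes a nine-carbon chain in one convergent step. The forward step needs bromine–lithium exchange with the C4 hydroxyl present as its alkoxide, and a single acyl transfer.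

**20 ⇒ 19.** The amide C–N bond is cut; this is a routine acylation.

**18 ⇒ 17.** The C4–H bond is removed, returning the stereocenter to a carbonyl group. With no neighbouring stereocenter, a catalyst-controlled ketone reduction is the most dependable source of (R)-C4. The forward step must deliver hydride to the Si face in a non-acidic medium.

**17 ⇒ 16.** The C8–Br bond is cut. Bromination is placed on the ketone because the later benzylic alcohol is more delicate; C8 is the only free ring carbon, so no regiochemical question arises.

**16 ⇒ 15.** The C4 carbonyl is traced to the C3=C4 alkene that the annulation delivers. The forward oxidation must place oxygen on the benzylic carbon C4 and not on C3.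

**15 ⇒ 10 + 11.** Three bonds are cut: O1–C8a, C4–C4a and O1–C2. The pyran ring disappears and a bicyclic intermediate becomes a monocyclic aryne precursor plus a five-carbon enal, the largest simplification in the plan. The forward step needs regioselective addition to the aryne and protecting groups that tolerate fluoride.

**10 ⇒ 7 (through 8 and 9).** The C–Si and O–S bonds are cut. The sulfonate sits on the oxygen para to the methyl group and the silane between two oxygens, so both can be installed from an ortho-bromophenol by silyl migration from oxygen to carbon.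

**7 ⇒ 6.** The C–Br bond is cut. The two positions ortho to the hydroxyl of 6 are equivalent, so only over-bromination must be avoided.

**6 ⇒ 5.** The phenol C–O bond is traced to a C–B bond. This oxygen is para to the methyl group and meta to both ether oxygens, a position electrophilic substitution cannot reach. A Baeyer–Villiger or Dakin oxidation of the corresponding benzaldehyde was rejected: an aryl group with two meta alkoxy groups and no ortho or para donor migrates poorly, so hydride migration to the benzoic acid should dominate. Oxidation of a C–B bond has no such competition.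

**5 ⇒ 3 (through 4).** The benzyl ethers are exchanged for silyl ethers. Benzyl groups have unhindered aromatic C–H bonds that would themselves be borylated; silyl ethers have none and shield the two flanking ring positions.

**3 ⇒ 2 and 2 ⇒ 1.** The C–B bond is traced to C–H and the O–Si bonds to the free diol. Sterically governed C–H borylation selects the only ring C–H with two hydrogen neighbours, and the starting diol is cheap.

## Other disconnections considered

**Alternative 1:** The cut removes the ketone carbon itself: both C8–C(=O) and C(=O)–CH2 are broken. This leaves the aryl bromide (18 of the chosen route), carbon monoxide and the alkylborane A2, 9-(2-phenylethyl)-9-borabicyclo[3.3.1]nonane, available from styrene and 9-BBN. In the forward step zerovalent palladium from Pd(PPh3)4 would insert into the C8–Br bond, CO would insert, A2 would transfer its alkyl group and reductive elimination would give A1, 1-[(4R)-5,7-bis(benzyloxy)-4-hydroxy-2,2,6-trimethylchroman-8-yl]-3-phenylpropan-1-one, the same structure as 22.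
- In its favour: no strong base is needed, so the C4 hydroxyl needs neither deprotonation nor protection, and the side chain comes from styrene and CO.
- Against it here: the bromide is flanked by two ortho oxygen substituents on a very electron-rich ring, so oxidative addition should be slow, and CO lowers the electron density at palladium further. Direct alkyl–aryl coupling without CO and β-hydride elimination are competing paths, and a toxic gas is required.
- Comparison: structurally it is a variant of step 12, not a different ring strategy. On step economy it is equal (one step from 18; making A2 in the flask balances making 20). On functional-group tolerance it is the better of the two. The chosen bromine–lithium exchange is preferred because its rate does not depend on the electronic character of the ring.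

**Alternative 2:** The cut breaks three bonds of the benzene ring (C5–C6, C7–C8, C4a–C5). The fragments are the diazoketone A4, 2-diazo-1-[(4R)-4-(tert-butyldimethylsilyloxy)-6,6-dimethyl-5,6-dihydro-4H-pyran-2-yl]ethan-1-one, and the siloxyalkyne A5, triisopropyl(prop-1-yn-1-yloxy)silane. Irradiation of A4 would give a vinylketene by Wolff rearrangement; (2+2) addition of A5, 4π opening of the cyclobutenone and 6π closure would give A3, (4R)-4-(tert-butyldimethylsilyloxy)-2,2,6-trimethyl-7-(triisopropylsilyloxy)chroman-5-ol.
- In its favour: the arene substitution pattern follows from connectivity, so the regiochemical question the aryne must answer does not arise. The stereocenter is carried in, and both oxygen protecting groups leave with fluoride, so no hydrogenolysis is run near the C4–O bond. On these three points it is the better plan.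
- Against it here: A4 needs a multi-step synthesis and a resolution that discards half the material. It also combines a diazoketone, a photochemical step and an allylic silyloxy group on an enol ether that is prone to elimination. A3 still lacks the C8 acyl group, so bromination and acylation remain.
- Comparison: structurally the benzene ring is made last instead of first. Mechanistically both plans rest on a pericyclic cascade through a four-membered ring. On step economy the alternative is clearly longer.

**Alternative 3:** The cut breaks C3–C4 and O1–C2, leaving isobutene and the aldehyde A7, 2,4-bis(benzyloxy)-6-hydroxy-3-methylbenzaldehyde, which could come from 6 by ortho-formylation. A confined chiral Brønsted acid of the imidodiphosphorimidate type would activate the aldehyde; isobutene would add to its carbon and the phenol oxygen would trap the tertiary cation, giving A6, (4R)-5,7-bis(benzyloxy)-2,2,6-trimethylchroman-4-ol.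
- In its favour: the ring and the stereocenter are made in one catalytic step without a redox detour, and A6 would be two steps from 6 where the chosen route needs more. On step economy it is the better plan.
- Against it here: A6 is exactly the kind of benzylic alcohol a strong acid ionises. The resulting ortho-quinone methide could add a second isobutene or re-close with loss of enantiopurity. The aldehyde carbon is deactivated by three oxygen donors and an internal hydrogen bond, and its two ortho substituents may not fit a confined pocket. Ene-type addition without ring closure and isobutene oligomerisation are further risks.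
- Comparison: structurally it ends at the debromo analogue of 18, from which bromination, acylation and hydrogenolysis would follow as in the chosen plan. Mechanistically it is cationic under strong acid, whereas the chosen plan is neutral and separates ring formation from creation of the stereocenter. The chosen plan is the more dependable; the alternative is the shorter.

Key step: step 7

## Steps

Step 1
Reactants: 1 2-methylbenzene-1,3-diol (2-methylresorcinol)
Product: 2 1,3-bis(tert-butyldimethylsilyloxy)-2-methylbenzene
Conditions: TBSCl (2.3 equiv), imidazole, DMF, rt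
Reagents that add atoms: tert-butyldimethylsilyl chloride, CC(C)(C)[Si](C)(C)Cl
Why: Routine O-silylation of both phenols; the bulky silyl ethers have no aromatic C–H bonds and shield the two ring positions next to them for step 2.

Step 2
Reactants: 2 1,3-bis(tert-butyldimethylsilyloxy)-2-methylbenzene
Product: 3 2-[3,5-bis(tert-butyldimethylsilyloxy)-4-methylphenyl]-4,4,5,5-tetramethyl-1,3,2-dioxaborolane
Conditions: [Ir(OMe)(cod)]2 (1.5 mol%), 4,4'-di-tert-butyl-2,2'-bipyridine (3 mol%), B2pin2 (1.0 equiv), THF, 80 °C
Reagents that add atoms: bis(pinacolato)diboron, CC1(C)OB(OC1(C)C)B1OC(C)(C)C(C)(C)O1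
Why: Iridium-catalysed aromatic C–H borylation is governed by sterics and avoids C–H bonds with an ortho substituent; the only ring C–H with two hydrogen neighbours is the one para to the methyl group, so boron should enter there alone.

Step 3
Reactants: 3 2-[3,5-bis(tert-butyldimethylsilyloxy)-4-methylphenyl]-4,4,5,5-tetramethyl-1,3,2-dioxaborolane
Product: 5 2-[3,5-bis(benzyloxy)-4-methylphenyl]-4,4,5,5-tetramethyl-1,3,2-dioxaborolane, via dicesium 2-methyl-5-(4,4,5,5-tetramethyl-1,3,2-dioxaborolan-2-yl)benzene-1,3-diolate 4 (not isolated)
Conditions: CsF (4 equiv), BnBr (2.5 equiv), DMF, rt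
Reagents that add atoms: benzyl bromide, BrCc1ccccc1
Why: Fluoride cleaves the aryl silyl ethers to diolate 4, which is O-benzylated in the same flask (Williamson ether synthesis); the C–B bond is meta to both oxygens, so protodeboronation gets no assistance from the phenoxides.

Step 4
Reactants: 5 2-[3,5-bis(benzyloxy)-4-methylphenyl]-4,4,5,5-tetramethyl-1,3,2-dioxaborolane
Product: 6 3,5-bis(benzyloxy)-4-methylphenol
Conditions: 30% H2O2, aq. NaOH, THF, 0 °C → rt; then buffer to pH 6
Reagents that add atoms: hydrogen peroxide, OO
Why: Oxidation of an arylboronic ester with alkaline hydrogen peroxide, in which the aryl group shifts from boron to oxygen with no competing migrating group; benzyl ethers are inert.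

Step 5
Reactants: 6 3,5-bis(benzyloxy)-4-methylphenol
Product: 7 3,5-bis(benzyloxy)-2-bromo-4-methylphenol
Conditions: NBS (1.0 equiv), CH2Cl2, −78 → 0 °C
Reagents that add atoms: N-bromosuccinimide, O=C1CCC(=O)N1Br
Why: Electrophilic aromatic bromination; the two free positions are equivalent (each ortho to the hydroxyl, ortho to one benzyloxy group and para to the other), so stoichiometry and low temperature only have to prevent a second bromination.

Step 6
Reactants: 7 3,5-bis(benzyloxy)-2-bromo-4-methylphenol
Product: 10 3,5-bis(benzyloxy)-4-methyl-2-(trimethylsilyl)phenyl trifluoromethanesulfonate, via [3,5-bis(benzyloxy)-2-bromo-4-methylphenoxy]trimethylsilane 8 (not isolated), via lithium 3,5-bis(benzyloxy)-4-methyl-2-(trimethylsilyl)phenoxide 9 (not isolated)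
Conditions: HMDS, THF, 65 °C, then evaporation; n-BuLi (1.1 equiv), THF, −90 °C; Tf2O (1.2 equiv), −90 → −70 °C
Reagents that add atoms: hexamethyldisilazane, C[Si](C)(C)N[Si](C)(C)C; trifluoromethanesulfonic anhydride, O=S(=O)(OS(=O)(=O)C(F)(F)F)C(F)(F)F
Why: O-silylation gives 8; bromine–lithium exchange then triggers the 1,3 shift of silicon from oxygen to carbon (retro-Brook rearrangement) to phenoxide 9, which is triflated in the same flask, the standard one-flask route to ortho-silylaryl triflates. The exchange at −90 °C should be far faster than deprotonation of the benzyl ethers.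

Step 7
Reactants: 10 3,5-bis(benzyloxy)-4-methyl-2-(trimethylsilyl)phenyl trifluoromethanesulfonate, 11 3-methylbut-2-enal
Product: 15 5,7-bis(benzyloxy)-2,2,6-trimethyl-2H-chromene, via 3,5-bis(benzyloxy)-4-methyl-1,2-didehydrobenzene 12 (not isolated), via 3,5-bis(benzyloxy)-4-methyl-2-(2-methylprop-1-en-1-yl)-2H-1-benzoxete 13 (not isolated), via 3,5-bis(benzyloxy)-4-methyl-6-(3-methylbut-2-en-1-ylidene)cyclohexa-2,4-dien-1-one 14 (not isolated)
Conditions: CsF (3 equiv), 11 (5 equiv), MeCN, rt, slow addition of 10
Reagents that add atoms: none
Why: Fluoride attacks the trimethylsilyl group of 10 and loss of triflate releases aryne 12. The carbonyl oxygen of 11 adds to the aryne carbon remote from the adjacent benzyloxy group (the future C8a), because that σ-withdrawing group distorts the triple bond and stabilises the aryl anion developing on the carbon next to it (the future C4a); the anion closes onto the carbonyl carbon to give benzoxete 13, a stepwise (2+2) addition. Thermal 4π opening of 13 gives ortho-quinone methide 14, and the pyran ring then closes by thermal disrotatory oxa-6π electrocyclisation, the carbonyl oxygen bonding to the dimethyl-substituted terminus (O1–C2) with return of aromaticity. The closest known reaction type is the fluoride-induced annulation of ortho-silylaryl triflates with α,β-unsaturated aldehydes to 2H-chromenes. No stereocenter is formed, since C2 carries two methyl groups. The step needs regioselectivity in the first C–O bond, which the benzyloxy group next to the triple bond of 12 secures. It also needs carbonyl addition to win over ene reaction, (4+2) addition and capture of 14 by a second aryne, which the excess of 11, its β,β-disubstitution and the slow release of 12 should secure. Benzyl ethers are inert to CsF, which silyl ethers would not be.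

Step 8
Reactants: 15 5,7-bis(benzyloxy)-2,2,6-trimethyl-2H-chromene
Product: 16 5,7-bis(benzyloxy)-2,2,6-trimethylchroman-4-one
Conditions: FeCl2 (10 mol%), neocuproine (10 mol%), PhSiH3 (2 equiv), EtOH, air, rt
Reagents that add atoms: dioxygen, O=O
Why: Iron-catalysed Wacker-type oxidation by hydrogen-atom transfer (Mukaiyama-type): a hydrogen atom adds to C3 to give the aryl-stabilised radical at C4, which captures O2, and the peroxide collapses to the ketone. Radical stability fixes oxygen at C4, whereas a palladium Wacker oxidation would favour C3.

Step 9
Reactants: 16 5,7-bis(benzyloxy)-2,2,6-trimethylchroman-4-one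
Product: 17 5,7-bis(benzyloxy)-8-bromo-2,2,6-trimethylchroman-4-one
Conditions: NBS (1.05 equiv), MeCN, 0 °C → rt
Reagents that add atoms: N-bromosuccinimide, O=C1CCC(=O)N1Br
Why: Electrophilic aromatic bromination at C8, the only unsubstituted ring carbon, which is ortho to O1 and to the C7 benzyloxy group and para to the C5 benzyloxy group; without acid or radical initiation the α-carbon C3 should not react.

Step 10
Reactants: 17 5,7-bis(benzyloxy)-8-bromo-2,2,6-trimethylchroman-4-one
Product: 18 (4R)-5,7-bis(benzyloxy)-8-bromo-2,2,6-trimethylchroman-4-ol
Conditions: RuCl[(R,R)-TsDPEN](p-cymene) (2 mol%), HCO2H/Et3N (1:2), DMF, 40 °C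
Reagents that add atoms: none
Why: Noyori asymmetric transfer hydrogenation; with the (R,R) ligand the fused aryl ring lies under the η6-arene of the catalyst and hydride goes to the Si face of C4 (priorities OH > C4a > C3), which should set (R)-C4 as with other benzo-fused cyclic aryl ketones. The amine-rich formate medium keeps the ionisable benzylic alcohol away from acid.

Step 11
Reactants: 19 3-phenylpropanoyl chloride
Product: 20 N-methoxy-N-methyl-3-phenylpropanamide
Conditions: MeNH(OMe)·HCl (1.1 equiv), K2CO3, EtOAc/H2O, 0 °C → rt
Reagents that add atoms: N,O-dimethylhydroxylamine hydrochloride, CNOC.Cl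
Why: Schotten–Baumann acylation of the amine by the acid chloride gives the Weinreb amide.

Step 12
Reactants: 18 (4R)-5,7-bis(benzyloxy)-8-bromo-2,2,6-trimethylchroman-4-ol, 20 N-methoxy-N-methyl-3-phenylpropanamide
Product: 22 1-[(4R)-5,7-bis(benzyloxy)-4-hydroxy-2,2,6-trimethylchroman-8-yl]-3-phenylpropan-1-one, via lithium (4R)-5,7-bis(benzyloxy)-8-lithio-2,2,6-trimethylchroman-4-olate 21 (not isolated)
Conditions: n-BuLi (1.05 equiv), THF, −78 °C; t-BuLi (2.1 equiv), −78 °C; then 20 (1.5 equiv), −78 → 0 °C; aq. NH4Cl
Reagents that add atoms: none
Why: The hydroxyl is deprotonated first, then bromine–lithium exchange gives dilithio species 21, whose C8 carbanion (flanked by two coordinating oxygens) acylates the Weinreb amide; the chelated tetrahedral adduct prevents a second addition. No bond to C4 is touched, so the configuration is kept.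

Step 13
Reactants: 22 1-[(4R)-5,7-bis(benzyloxy)-4-hydroxy-2,2,6-trimethylchroman-8-yl]-3-phenylpropan-1-one
Product: 23 1-[(4R)-4,5,7-trihydroxy-2,2,6-trimethylchroman-8-yl]-3-phenylpropan-1-one (the target)
Conditions: H2 (1 atm), 10% Pd/C, EtOAc, rt, stopped at full debenzylation
Reagents that add atoms: none
Why: Hydrogenolysis of aryl benzyl ethers in a neutral aprotic solvent should be faster than cleavage of the secondary benzylic C4–OH, which the electron-withdrawing C8 acyl group makes less prone to ionise. The ketone, hydrogen-bonded to the freed C7 hydroxyl, should resist reduction at this pressure.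

## Compound list

1 | 2-methylbenzene-1,3-diol | Cc1c(O)cccc1O | starting material
2 | 1,3-bis(tert-butyldimethylsilyloxy)-2-methylbenzene | Cc1c(O[Si](C)(C)C(C)(C)C)cccc1O[Si](C)(C)C(C)(C)C | intermediate
3 | 2-[3,5-bis(tert-butyldimethylsilyloxy)-4-methylphenyl]-4,4,5,5-tetramethyl-1,3,2-dioxaborolane | Cc1c(O[Si](C)(C)C(C)(C)C)cc(B2OC(C)(C)C(C)(C)O2)cc1O[Si](C)(C)C(C)(C)C | intermediate
4 | dicesium 2-methyl-5-(4,4,5,5-tetramethyl-1,3,2-dioxaborolan-2-yl)benzene-1,3-diolate | Cc1c([O-])cc(B2OC(C)(C)C(C)(C)O2)cc1[O-].[Cs+].[Cs+] | intermediate (not isolated)
5 | 2-[3,5-bis(benzyloxy)-4-methylphenyl]-4,4,5,5-tetramethyl-1,3,2-dioxaborolane | Cc1c(OCc2ccccc2)cc(B2OC(C)(C)C(C)(C)O2)cc1OCc1ccccc1 | intermediate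
6 | 3,5-bis(benzyloxy)-4-methylphenol | Cc1c(OCc2ccccc2)cc(O)cc1OCc1ccccc1 | intermediate
7 | 3,5-bis(benzyloxy)-2-bromo-4-methylphenol | Cc1c(OCc2ccccc2)cc(O)c(Br)c1OCc1ccccc1 | intermediate
8 | [3,5-bis(benzyloxy)-2-bromo-4-methylphenoxy]trimethylsilane | Cc1c(OCc2ccccc2)cc(O[Si](C)(C)C)c(Br)c1OCc1ccccc1 | intermediate (not isolated)
9 | lithium 3,5-bis(benzyloxy)-4-methyl-2-(trimethylsilyl)phenoxide | Cc1c(OCc2ccccc2)cc([O-])c([Si](C)(C)C)c1OCc1ccccc1.[Li+] | intermediate (not isolated)
10 | 3,5-bis(benzyloxy)-4-methyl-2-(trimethylsilyl)phenyl trifluoromethanesulfonate | Cc1c(OCc2ccccc2)cc(OS(=O)(=O)C(F)(F)F)c([Si](C)(C)C)c1OCc1ccccc1 | intermediate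
11 | 3-methylbut-2-enal | CC(C)=CC=O | starting material
12 | 3,5-bis(benzyloxy)-4-methyl-1,2-didehydrobenzene | CC1=C(OCc2ccccc2)C#CC=C1OCc1ccccc1 | intermediate (not isolated)
13 | 3,5-bis(benzyloxy)-4-methyl-2-(2-methylprop-1-en-1-yl)-2H-1-benzoxete | Cc1c(OCc2ccccc2)cc2OC(C=C(C)C)c2c1OCc1ccccc1 | intermediate (not isolated)
14 | 3,5-bis(benzyloxy)-4-methyl-6-(3-methylbut-2-en-1-ylidene)cyclohexa-2,4-dien-1-one | CC(C)=CC=C1C(=O)C=C(OCc2ccccc2)C(C)=C1OCc1ccccc1 | intermediate (not isolated)
15 | 5,7-bis(benzyloxy)-2,2,6-trimethyl-2H-chromene | Cc1c(OCc2ccccc2)cc2c(c1OCc1ccccc1)C=CC(C)(C)O2 | intermediate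
16 | 5,7-bis(benzyloxy)-2,2,6-trimethylchroman-4-one | Cc1c(OCc2ccccc2)cc2c(c1OCc1ccccc1)C(=O)CC(C)(C)O2 | intermediate
17 | 5,7-bis(benzyloxy)-8-bromo-2,2,6-trimethylchroman-4-one | Cc1c(OCc2ccccc2)c(Br)c2c(c1OCc1ccccc1)C(=O)CC(C)(C)O2 | intermediate
18 | (4R)-5,7-bis(benzyloxy)-8-bromo-2,2,6-trimethylchroman-4-ol | Cc1c(OCc2ccccc2)c(Br)c2c(c1OCc1ccccc1)[C@H](O)CC(C)(C)O2 | intermediate
19 | 3-phenylpropanoyl chloride | O=C(Cl)CCc1ccccc1 | starting material
20 | N-methoxy-N-methyl-3-phenylpropanamide | CON(C)C(=O)CCc1ccccc1 | intermediate
21 | lithium (4R)-5,7-bis(benzyloxy)-8-lithio-2,2,6-trimethylchroman-4-olate | Cc1c(OCc2ccccc2)c([Li])c2c(c1OCc1ccccc1)[C@H]([O-])CC(C)(C)O2.[Li+] | intermediate (not isolated)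
22 | 1-[(4R)-5,7-bis(benzyloxy)-4-hydroxy-2,2,6-trimethylchroman-8-yl]-3-phenylpropan-1-one | Cc1c(OCc2ccccc2)c(C(=O)CCc2ccccc2)c2c(c1OCc1ccccc1)[C@H](O)CC(C)(C)O2 | intermediate
23 | 1-[(4R)-4,5,7-trihydroxy-2,2,6-trimethylchroman-8-yl]-3-phenylpropan-1-one | Cc1c(O)c(C(=O)CCc2ccccc2)c2c(c1O)[C@H](O)CC(C)(C)O2 | target

## Step count and least certain steps

Total: 13 steps. Longest linear sequence: 12 steps (steps 1–10, 12 and 13, from 1 to 23); step 11 is a one-step side branch.

**Step 7 (key step).** The most likely failure is loss of the aryne to other partners: a second aryne can capture the ortho-quinone methide, the aryne can add to the product alkene, or fluoride-promoted self-condensation of the enal can leave too little aldehyde to trap the aryne. The cause is that an enal oxygen is only a weak nucleophile. The fallback sets out from 6 and 11 and returns at 15: condensation with PhB(OH)2 and AcOH in toluene at reflux. This attaches the aldehyde carbon ortho to the phenol oxygen through the aryl borate, loses water to the same ortho-quinone methide and closes by oxa-6π. Both ortho positions of 6 are equivalent, so the same chromene results and no new compound is made.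

**Step 8.** The most likely failure is incomplete oxygen transfer: a second hydrogen-atom transfer to the benzylic radical (net alkene reduction), or arrest at the alcohol or hydroperoxide stage. The cause is that oxygen capture and hydrogen delivery compete at a hindered, very electron-rich benzylic radical. The fallback sets out from 15 and returns at 16: Mukaiyama hydration (Co(acac)2, PhSiH3, O2, i-PrOH/THF, rt) to racemic 5,7-bis(benzyloxy)-2,2,6-trimethylchroman-4-ol F1, followed by oxidation with MnO2 in CH2Cl2.

**Step 10.** The most likely failure is poor facial selectivity or slow turnover, because the carbonyl is deactivated by three oxygen donors and crowded by the C5 benzyloxy group. Erosion of enantiopurity through reversible ionisation of the product is also possible if the medium turns acidic. The fallback sets out from 15 and returns at 18: rhodium-catalysed asymmetric hydroboration ([Rh(cod)2]BF4, QUINAP, catecholborane, THF; then H2O2/NaOH), using the ligand antipode that places the hydroxyl at C4 with (R) configuration (expected to be the (R) ligand by analogy with simple vinylarenes). This gives (4R)-5,7-bis(benzyloxy)-2,2,6-trimethylchroman-4-ol F2, and bromination with NBS in MeCN at −20 °C then gives 18.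

**Step 12.** The most likely failure is proton transfer in place of acyl transfer: the hindered C8 carbanion can deprotonate the α-CH2 of the amide, or exchange can stay incomplete because the lithium alkoxide aggregates. The fallback sets out from 18 and returns at 22:
- silylation (TESCl, imidazole, DMF) to [(4R)-5,7-bis(benzyloxy)-8-bromo-2,2,6-trimethylchroman-4-yl]oxy(triethyl)silane F3;
- exchange with t-BuLi at −78 °C and addition to the more electrophilic 3-phenylpropanal, giving 1-[(4R)-5,7-bis(benzyloxy)-2,2,6-trimethyl-4-(triethylsilyloxy)chroman-8-yl]-3-phenylpropan-1-ol F4;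
- oxidation with Dess–Martin periodinane/NaHCO3 to 1-[(4R)-5,7-bis(benzyloxy)-2,2,6-trimethyl-4-(triethylsilyloxy)chroman-8-yl]-3-phenylpropan-1-one F5;
- desilylation with TBAF/AcOH in THF.

**Step 13.** The most likely failure is over-reduction: hydrogenolysis of the benzylic C4–O bond once the phenols are free and the ring is at its most electron-rich, or ionisation of that alcohol on a slightly acidic catalyst. The fallback sets out from 22 and returns at 23:
- silylation (TBSCl, imidazole, DMF) to 1-[(4R)-5,7-bis(benzyloxy)-4-(tert-butyldimethylsilyloxy)-2,2,6-trimethylchroman-8-yl]-3-phenylpropan-1-one F6;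
- hydrogenolysis (H2, Pd/C, EtOAc), in which the bulky silyl ether shields the C4–O bond, to 1-[(4R)-4-(tert-butyldimethylsilyloxy)-5,7-dihydroxy-2,2,6-trimethylchroman-8-yl]-3-phenylpropan-1-one F7;
- desilylation with TBAF buffered by AcOH in THF at 0 °C.

## Further compounds

F0 | step 7 | none | none
F1 | step 8 | racemic 5,7-bis(benzyloxy)-2,2,6-trimethylchroman-4-ol | Cc1c(OCc2ccccc2)cc2c(c1OCc1ccccc1)C(O)CC(C)(C)O2
F2 | step 10 | (4R)-5,7-bis(benzyloxy)-2,2,6-trimethylchroman-4-ol | Cc1c(OCc2ccccc2)cc2c(c1OCc1ccccc1)[C@H](O)CC(C)(C)O2
F3 | step 12 | [(4R)-5,7-bis(benzyloxy)-8-bromo-2,2,6-trimethylchroman-4-yl]oxy(triethyl)silane | Cc1c(OCc2ccccc2)c(Br)c2c(c1OCc1ccccc1)[C@H](O[Si](CC)(CC)CC)CC(C)(C)O2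
F4 | step 12 | 1-[(4R)-5,7-bis(benzyloxy)-2,2,6-trimethyl-4-(triethylsilyloxy)chroman-8-yl]-3-phenylpropan-1-ol (both epimers at the new carbinol carbon) | Cc1c(OCc2ccccc2)c(C(O)CCc2ccccc2)c2c(c1OCc1ccccc1)[C@H](O[Si](CC)(CC)CC)CC(C)(C)O2
F5 | step 12 | 1-[(4R)-5,7-bis(benzyloxy)-2,2,6-trimethyl-4-(triethylsilyloxy)chroman-8-yl]-3-phenylpropan-1-one | Cc1c(OCc2ccccc2)c(C(=O)CCc2ccccc2)c2c(c1OCc1ccccc1)[C@H](O[Si](CC)(CC)CC)CC(C)(C)O2
F6 | step 13 | 1-[(4R)-5,7-bis(benzyloxy)-4-(tert-butyldimethylsilyloxy)-2,2,6-trimethylchroman-8-yl]-3-phenylpropan-1-one | Cc1c(OCc2ccccc2)c(C(=O)CCc2ccccc2)c2c(c1OCc1ccccc1)[C@H](O[Si](C)(C)C(C)(C)C)CC(C)(C)O2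
F7 | step 13 | 1-[(4R)-4-(tert-butyldimethylsilyloxy)-5,7-dihydroxy-2,2,6-trimethylchroman-8-yl]-3-phenylpropan-1-one | Cc1c(O)c(C(=O)CCc2ccccc2)c2c(c1O)[C@H](O[Si](C)(C)C(C)(C)C)CC(C)(C)O2
A1 | alternative 1 | 1-[(4R)-5,7-bis(benzyloxy)-4-hydroxy-2,2,6-trimethylchroman-8-yl]-3-phenylpropan-1-one | Cc1c(OCc2ccccc2)c(C(=O)CCc2ccccc2)c2c(c1OCc1ccccc1)[C@H](O)CC(C)(C)O2
A2 | alternative 1 | 9-(2-phenylethyl)-9-borabicyclo[3.3.1]nonane | C(Cc1ccccc1)B1C2CCCC1CCC2
A3 | alternative 2 | (4R)-4-(tert-butyldimethylsilyloxy)-2,2,6-trimethyl-7-(triisopropylsilyloxy)chroman-5-ol | Cc1c(O[Si](C(C)C)(C(C)C)C(C)C)cc2c(c1O)[C@H](O[Si](C)(C)C(C)(C)C)CC(C)(C)O2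
A4 | alternative 2 | 2-diazo-1-[(4R)-4-(tert-butyldimethylsilyloxy)-6,6-dimethyl-5,6-dihydro-4H-pyran-2-yl]ethan-1-one | [N-]=[N+]=CC(=O)C1=C[C@H](O[Si](C)(C)C(C)(C)C)CC(C)(C)O1
A5 | alternative 2 | triisopropyl(prop-1-yn-1-yloxy)silane | CC#CO[Si](C(C)C)(C(C)C)C(C)C
A6 | alternative 3 | (4R)-5,7-bis(benzyloxy)-2,2,6-trimethylchroman-4-ol | Cc1c(OCc2ccccc2)cc2c(c1OCc1ccccc1)[C@H](O)CC(C)(C)O2
A7 | alternative 3 | 2,4-bis(benzyloxy)-6-hydroxy-3-methylbenzaldehyde | Cc1c(OCc2ccccc2)cc(O)c(C=O)c1OCc1ccccc1
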